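A small charge of D, 0.05 mol% on 20 mM of J, turns J and Q into Z in the flask, with E present at 5.5 µM. The meeting had to say how strongly the rate of making Z answers to Q.

| setting | autumn | dusk | noon | flask |
|---|---|---|---|---|
| J | 20 mM | 20 mM | 20 mM | 20 mM |
| Q | 1.5 equiv | 1.5 equiv | 2.2 equiv | 1.50 equiv |
| D | 0.034 mol% | 0.075 mol% | 0.05 mol% | 0.05 mol% |
| E | 5.5 µM | 5.5 µM | 5.5 µM | 5.5 µM |
| remark | run made earlier | run made earlier | run made earlier |  |

| run | time / min | Z / % | J / % |
|---|---|---|---|
| autumn | 4.00 | 15 | 40 |
| autumn | 8.00 | 36 | 23 |
| autumn | 12.0 | 52 | 11 |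
| autumn | 15.0 | 62 | 7 |
| autumn | 20.0 | 77 | 0 |
| autumn | 25.0 | 85 | 1 |
| dusk | 1.50 | 16 | 40 |
| dusk | 5.00 | 58 | 8 |
| dusk | 8.00 | 80 | 0 |
| dusk | 15.0 | 100 | 3 |
| dusk | 20.0 | 101 | 0 |
| dusk | 25.0 | 100 | 0 |
| noon | 5.00 | 42 | 15 |
| noon | 10.0 | 78 | 2 |
| noon | 15.0 | 95 | 0 |
| noon | 20.0 | 101 | 0 |
| noon | 25.0 | 100 | 1 |

(standard deviation of a reading: 1.5 percentage points)

* apparent order in Q when 5.0% of the J are converted (percent change of the rate of making Z for one percent more Q charged)

Minutes. The first speaker compared average rates, Z over time, at about the same Z. From the autumn and dusk runs she reported an order in D of 1.30. She therefore put a run at 0.05 mol% of D and 1.50 equiv of Q at 0.0684 /min, in fractions of the J charged. The noon run, at 2.2 equiv, averaged 0.0800 /min over its first two readings, so against the charged ratio of 1.47 she proposed an order of 0.411.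

The second speaker objected that, if each Z uses one Q, those averages were not taken at the charged Q. He estimated the mean Z over the noon averages at 30.0% of the J charged and took the same Z for the run put at 1.50 equiv, so his estimate of the ratio of Q actually present was 1.58. Going round once more with that ratio, he gave the Q share, the percent change of the Z rate per percent more Q present, as 0.342. The meeting committed to this value, noting that it comes from readings near Z of 60.0%, not from 5.0% conversion.

The forecast, made separately, gave 0.3, lower than this reckoning, on the grounds “That is only 10–13% more for 47% more Q”.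

The simulation gives the flask an order in Q of 0.16 at 5.0% conversion.

    J + D → D + G (k = 1800 /M/s)
    Q + X → D + Z (k = 250 /M/s)
    D + G ⇌ X (K = 2600 /M, k = 1100 /M/s)
    D + E ⇌ L, settled at all times (K = 5.50 × 10⁵ /M)

In the flask, G is made 2.16 times as fast as it is used up at 1.72 min, each step taken net, and one percent more on the constants of D + G to X, forward and back together, changes the rate by 0.84 percent (its degree of rate control), more than the 0.16 percent that one percent more Q charged brings at 5.0% conversion. That order in Q of the flask stands below the 0.342 read from the earlier runs near Z of 60.0%, and G in the flask holds 45.0% of the J charged at 2.50 min.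

The numbers in the tables are calculated for an exercise, noise included.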